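**Plan**
1. Two cuts only. The diaryl ether bond at the ether carbon of ring A (the 3,5-dibromo-2-hydroxyphenyl ring) is cut as "carbene carbon + O–H", not as aryl halide + phenoxide. The two C–Br bonds of ring B (the 3,6-dibromo-2-oxyphenol ring) are cut back to the C–H bonds of veratrole.
2. Enabling feature: in ring A the ether carbon C1 sits next to the hydroxyl carbon C2, so C1(OAr)=C2(OH) is the enol of an α-aryloxy ketone. C1 can therefore be the diazo carbon of an o-quinone diazide, and the ring carbonyl becomes the free OH on aromatisation. Ring B is the C2v-symmetric 3,6-dibromocatechol, whose two OH groups (on C1, C2, each flanked by Br) are homotopic, so no protecting group is needed.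
3. Ring B first: veratrole is doubly ortho-lithiated and brominated (the para-dibromo pattern that electrophilic bromination cannot give), then demethylated.
4. Ring A: commercial 2-amino-4,6-dibromophenol is diazotised to the o-quinone diazide; the NH2 group fixes both the bromine pattern and the coupling position.
5. The rings are joined last, without protecting groups, by Rh(II)-carbenoid O–H insertion with aromatisation.
6. Stereochemistry: none to set.

Key step: step 4

Remark: the target has no stereocentre and no hindered axis, so it is achiral; "single enantiomer" therefore asks for no stereocontrol.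

**Step 1**
Reactants: 1 veratrole (1,2-dimethoxybenzene)
Product: 3 1,4-dibromo-2,3-dimethoxybenzene, via 3,6-dilithioveratrole 2 (not isolated)
Conditions: n-BuLi (3 equiv), TMEDA (3 equiv), hexane–Et2O, 0 °C → rt, 24 h; then BrCCl2CCl2Br (3.2 equiv), THF, −78 °C → rt
Reagents that add atoms: 1,2-dibromotetrachloroethane, BrC(Cl)(Cl)C(Cl)(Cl)Br
Why: Double directed ortho-metalation: each methoxy group directs lithiation to its free ortho position (C3, C6), as in the known dilithiation–carboxylation of veratrole, and the aryllithium is brominated by the positive-bromine donor.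

**Step 2**
Reactants: 3 1,4-dibromo-2,3-dimethoxybenzene
Product: 5 3,6-dibromocatechol, via 2,4,7-tribromo-1,3,2-benzodioxaborole 4 (not isolated)
Conditions: BBr3 (2.5 equiv), CH2Cl2, −78 °C → rt; then H2O
Reagents that add atoms: none
Why: Lewis-acid ether cleavage with BBr3; the aryl bromides are inert and the cyclic bromoborane is hydrolysed on work-up.

**Step 3**
Reactants: 6 2-amino-4,6-dibromophenol
Product: 8 2,4-dibromo-6-diazocyclohexa-2,4-dien-1-one, via 3,5-dibromo-2-hydroxybenzenediazonium chloride 7 (not isolated)
Conditions: NaNO2 (1.05 equiv), 2 M aq HCl–MeCN, 0 °C; then NaHCO3 to pH 6–7, CH2Cl2 extraction at 0 °C in the dark, MgSO4; kept as a cold solution, not concentrated to dryness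
Reagents that add atoms: sodium nitrite, [Na+].[O-]N=O
Why: Classical diazotisation of an o-aminophenol; the acidic o-hydroxydiazonium ion loses its phenolic proton on neutralisation to give the neutral diazo-oxide (o-quinone diazide), which is obtained free of acid and water for step 4.

**Step 4**
Reactants: 8 2,4-dibromo-6-diazocyclohexa-2,4-dien-1-one; 5 3,6-dibromocatechol
Product: 11 3,6-dibromo-2-(3,5-dibromo-2-hydroxyphenoxy)phenol, via rhodium carbenoid 9 (not isolated), via oxonium ylide 10 (not isolated)
Conditions: 8 in CH2Cl2 added over 2 h to 5 (3 equiv), Rh2(OAc)4 (2 mol %), 4 Å MS, CH2Cl2, 25 → 40 °C, dark, N2; excess 5 recovered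
Reagents that add atoms: none
Why: Proposed new method: Rh2(OAc)4 extrudes N2 from the cyclic α-diazo ketone 8 to give the electrophilic 2-oxocyclohexadienylidene carbenoid 9, one hydroxyl oxygen of 5 adds to its carbene carbon (C6 of 8, the former C–N carbon, which becomes the ether carbon of ring A) to give the oxonium ylide 10, in which ring A is already an aromatic phenolate, and a proton shift from O+ to O−, relayed by the neighbouring OH of ring B, releases the catalyst and 11, aromatisation of ring A being the driving force. The closest known reaction types are the Rh(II)-catalysed O–H insertion of α-diazo carbonyl compounds into phenols and the metal-catalysed aryl-transfer (C–H and X–H functionalisation) reactions of quinone diazides; new here is a free, halogenated catechol as the O–H partner and a di-ortho-substituted diaryl ether as the product. No ring is closed and no stereocentre is formed. The regiochemistry of ring A cannot vary, because the new C–O bond forms at the former C–N carbon and the carbonyl oxygen becomes the free OH, and that of ring B cannot vary, because the two OH groups of C2v-symmetric 5 are homotopic. The step needs O–H insertion to win over attack on the free ring positions C4/C5 of 5 (deactivated and each flanked by a bromine; Rh(II) carboxylates favour ylide formation at oxygen) and over a second insertion (5 in excess; both OH groups of 11 are flanked by Br and OAr). It also needs carbenoid formation to win over Wolff ring contraction and azo coupling of 8, which the catalyst, the absence of base and light, a temperature of at most 40 °C and slow addition of 8 should secure.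

**Compound list**
1 | veratrole (1,2-dimethoxybenzene) | COc1ccccc1OC | starting material
2 | 3,6-dilithioveratrole (1,4-dilithio-2,3-dimethoxybenzene) | COc1c([Li])ccc([Li])c1OC | intermediate
3 | 1,4-dibromo-2,3-dimethoxybenzene | COc1c(Br)ccc(Br)c1OC | intermediate
4 | 2,4,7-tribromo-1,3,2-benzodioxaborole | BrB1Oc2c(Br)ccc(Br)c2O1 | intermediate
5 | 3,6-dibromocatechol (3,6-dibromobenzene-1,2-diol) | Oc1c(Br)ccc(Br)c1O | intermediate
6 | 2-amino-4,6-dibromophenol | Nc1cc(Br)cc(Br)c1O | starting material
7 | 3,5-dibromo-2-hydroxybenzenediazonium chloride | Oc1c(Br)cc(Br)cc1[N+]#N.[Cl-] | intermediate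
8 | 2,4-dibromo-6-diazocyclohexa-2,4-dien-1-one (o-quinone diazide) | O=C1C(Br)=CC(Br)=CC1=[N+]=[N-] | intermediate
9 | rhodium carbenoid: (3,5-dibromo-6-oxocyclohexa-2,4-dien-1-ylidene)dirhodium tetraacetate, acetates drawn as counter-ions | O=C1C(Br)=CC(Br)=CC1=[Rh+2].[Rh+2].CC(=O)[O-].CC(=O)[O-].CC(=O)[O-].CC(=O)[O-] | intermediate
10 | oxonium ylide: 2,4-dibromo-6-[(3,6-dibromo-2-hydroxyphenyl)oxonio]phenolate | [O-]c1c(Br)cc(Br)cc1[OH+]c1c(Br)ccc(Br)c1O | intermediate
11 | 3,6-dibromo-2-(3,5-dibromo-2-hydroxyphenoxy)phenol | Oc1c(Br)cc(Br)cc1Oc1c(Br)ccc(Br)c1O | target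

**Step count:** 4 steps in total; longest linear sequence 3 steps (steps 1, 2, 4).

**Steps most likely to fail**

Step 4 (proposed new method). The carbenoid may be consumed before the weakly nucleophilic, doubly flanked hydroxyl reaches it. Possible competing processes are carbene dimerisation, C–C bond formation at the free ring positions of the catechol, hydrogen transfer from the catechol to the carbenoid (redox instead of insertion), Wolff ring contraction, and a second insertion into the product. The fallback uses known chemistry, sets out from 5 and returns at 11. Compound 5 (in excess) is mono-arylated by SNAr with commercial 2,4-dibromo-6-fluorobenzaldehyde (O=Cc1c(F)cc(Br)cc1Br; K2CO3, DMF, 60 °C). Fluoride ortho to the formyl group should be displaced in preference to the bromides, giving 2,4-dibromo-6-(3,6-dibromo-2-hydroxyphenoxy)benzaldehyde F1. Baeyer–Villiger (Dakin-type) oxidation with mCPBA in CH2Cl2 should give 2,4-dibromo-6-(3,6-dibromo-2-hydroxyphenoxy)phenyl formate F2, and methanolysis (K2CO3, MeOH) should give 11.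

Step 3. The neutral diazo-oxide may lose nitrogen, couple with unconsumed amine, or undergo light-induced ring contraction while it is neutralised, extracted and dried; as a halogenated diazo-oxide it is also an energetic material. The fallback sets out from 6 (and uses 5) and returns at 11 without any isolated diazo compound.
- 6 is diazotised as in step 3 to 7, which is not neutralised but treated in the acidic solution with KI (Sandmeyer-type iodination) to give 2,4-dibromo-6-iodophenol F3.
- O-Methylation (MeI, K2CO3, acetone) gives 1,5-dibromo-3-iodo-2-methoxybenzene F4.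
- One-pot oxidation and arylation (mCPBA, TsOH·H2O, MeCN; then 1,3,5-trimethoxybenzene) gives (3,5-dibromo-2-methoxyphenyl)(2,4,6-trimethoxyphenyl)iodonium tosylate F5.
- Metal-free O-arylation of excess 5 (K2CO3, MeCN, rt → 50 °C) should transfer the electron-poor, ortho-substituted aryl group and leave the trimethoxyphenyl group on iodine, giving 3,6-dibromo-2-(3,5-dibromo-2-methoxyphenoxy)phenol F6.
- BBr3 in CH2Cl2 then gives 11.

Step 1. The second metalation may stay incomplete, since the mono-lithio species is deprotonated only slowly, so that mono- and dibromide form together; the base may also attack TMEDA or the ether on long reaction times. The fallback sets out from 1 and returns at 3 without a dianion. Veratrole is lithiated once (n-BuLi, TMEDA, Et2O) and silylated (TMSCl) to (2,3-dimethoxyphenyl)trimethylsilane F7. A second lithiation ortho to the other methoxy group and silylation gives (2,3-dimethoxy-1,4-phenylene)bis(trimethylsilane) F8. Electrophilic ipso-bromodesilylation of both C–Si bonds (Br2, CH2Cl2, 0 °C) should then give 3.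

**Further compounds**
F1 | step 4 | 2,4-dibromo-6-(3,6-dibromo-2-hydroxyphenoxy)benzaldehyde | O=Cc1c(Br)cc(Br)cc1Oc1c(Br)ccc(Br)c1O
F2 | step 4 | 2,4-dibromo-6-(3,6-dibromo-2-hydroxyphenoxy)phenyl formate | O=COc1c(Br)cc(Br)cc1Oc1c(Br)ccc(Br)c1O
F3 | step 3 | 2,4-dibromo-6-iodophenol | Oc1c(Br)cc(Br)cc1I
F4 | step 3 | 1,5-dibromo-3-iodo-2-methoxybenzene | COc1c(Br)cc(Br)cc1I
F5 | step 3 | (3,5-dibromo-2-methoxyphenyl)(2,4,6-trimethoxyphenyl)iodonium 4-methylbenzenesulfonate | COc1c(Br)cc(Br)cc1[I+]c1c(OC)cc(OC)cc1OC.Cc1ccc(cc1)S(=O)(=O)[O-]
F6 | step 3 | 3,6-dibromo-2-(3,5-dibromo-2-methoxyphenoxy)phenol | COc1c(Br)cc(Br)cc1Oc1c(Br)ccc(Br)c1O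
F7 | step 1 | (2,3-dimethoxyphenyl)trimethylsilane | COc1cccc([Si](C)(C)C)c1OC
F8 | step 1 | (2,3-dimethoxy-1,4-phenylene)bis(trimethylsilane) | COc1c([Si](C)(C)C)ccc([Si](C)(C)C)c1OC
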